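**Retrosynthetic overview**
1. Target 19 is (−)-epicatechin 3-O-gallate-(4β→8)-(−)-epigallocatechin 3-O-gallate. It is opened first at the fifteen O-benzyl groups, then at the C4(upper)–C8(lower) bond, giving flavan-4-yl cation precursor 17 and nucleophile 13.
2. Upper unit 17: all three rings and C2/C3 come with (−)-epicatechin 14. Only O-benzylation, C4 oxidation and galloylation are added.
3. Lower unit 13: the disconnections are the C3–O ester, then C2/C3 (set together by hydrogenation of the racemising ketone 10 under dynamic kinetic resolution), then ring C. Ring C arises from the five-membered furan-3-one ring of 8/9 by a one-atom ring expansion, and 8/9 come from acyclic diazoketone 7 (aldehyde 1 + CHCl3 + phenol 3 + CH2N2).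
4. Enabling feature: in the 1,3,5-trioxygenated ring A, the O1-bearing carbon C8a lies next to the unsubstituted C4a, which is ortho/para to O1, O5 and O7. The C8a=C4a bond takes up the carbene carbon C4. In the resulting cyclopropane only the C4–C8a bond lies between a donor (O1) and an acceptor (C3=O), so only that bond breaks.
5. Ring order in the lower unit: rings A and B are bought; then the furanone ring plus cyclopropane/cycloheptatriene form (ring A dearomatised); then ring C forms as ring A is restored.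

Key step: step 4

Assumption: 1, 3, 12 and 14 are taken as catalogue compounds, and the catalyst antipode named in step 5 is assumed to give the (2R,3R) alcohol by analogy with 2-arylcyclohexanones; if the sense is opposite, its mirror image is used.

**Step 1**
Reactants: 1 3,4,5-tris(benzyloxy)benzaldehyde
Product: 2 (±)-2,2,2-trichloro-1-[3,4,5-tris(benzyloxy)phenyl]ethanol
Conditions: CHCl3, DBU, neat, 0 °C to rt
Reagents that add atoms: chloroform, ClC(Cl)Cl
Why: Base-mediated addition of the trichloromethyl anion to an aromatic aldehyde (opening move of the Jocic–Reeve sequence) should give the carbinol cleanly, and the new centre is left racemic on purpose because C2 becomes configurationally labile in 10 and is set only in step 5.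

**Step 2**
Reactants: 2 (±)-2,2,2-trichloro-1-[3,4,5-tris(benzyloxy)phenyl]ethanol; 3 3,5-bis(benzyloxy)phenol
Product: 5 (±)-2-[3,5-bis(benzyloxy)phenoxy]-2-[3,4,5-tris(benzyloxy)phenyl]acetic acid, via dichloroepoxide 4 (not isolated)
Conditions: NaOH (aq), BnEt3NCl (cat.), DME, 0 °C to rt; then HCl (aq)
Reagents that add atoms: sodium hydroxide, [Na+].[OH-] (oxygen of the carboxyl OH)
Why: Jocic–Reeve reaction: hydroxide closes 2 to dichloroepoxide 4, the phenoxide of 3 opens it at the benzylic carbon and hydroxide turns the remaining CCl2 carbon into the carboxylate, which installs the O1–C2 aryl ether and the C3 carbon in one flask (product racemic).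

**Step 3**
Reactants: 5 (±)-2-[3,5-bis(benzyloxy)phenoxy]-2-[3,4,5-tris(benzyloxy)phenyl]acetic acid
Product: 7 (±)-1-diazo-3-[3,5-bis(benzyloxy)phenoxy]-3-[3,4,5-tris(benzyloxy)phenyl]propan-2-one, via mixed anhydride 6 (not isolated)
Conditions: i-BuOCOCl, N-methylmorpholine, THF, −20 °C; then CH2N2, Et2O, 0 °C
Reagents that add atoms: diazomethane, C=[N+]=[N-]; isobutyl chloroformate, CC(C)COC(=O)Cl (its atoms stay only in 6)
Why: Acylation of diazomethane by a mixed carbonic anhydride (first half of the Arndt–Eistert sequence) should give the α-diazoketone under cold, neutral conditions that leave the benzyl ethers and the benzylic aryl ether alone, and no stereocentre is set.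

**Step 4**
Reactants: 7 (±)-1-diazo-3-[3,5-bis(benzyloxy)phenoxy]-3-[3,4,5-tris(benzyloxy)phenyl]propan-2-one
Product: 10 (±)-5,7-bis(benzyloxy)-2-[3,4,5-tris(benzyloxy)phenyl]chroman-3-one, via norcaradiene 8 (not isolated), via cycloheptafuranone 9 (not isolated)
Conditions: Rh2(OAc)4 (1 mol %), CH2Cl2, reflux, slow addition of 7; then CF3CO2H (cat.), 0 °C
Reagents that add atoms: none
Why: Rh2(OAc)4 expels N2 from 7 and the electrophilic carbene carbon (the future C4) adds across the C8a=C4a bond of the symmetric, electron-rich ring A (intramolecular Buchner reaction); this [2+1] cycloaddition over a three-atom tether closes the five-membered furan-3-one ring (O1, C2, C3, C4, C8a) together with the cyclopropane and gives norcaradiene 8, in valence equilibrium with cycloheptatriene 9. In 8 the C4–C8a bond is a donor–acceptor cyclopropane bond (donor O1 on C8a, acceptor C3=O on C4), so a trace of CF3CO2H should break exactly this bond while C4–C4a stays; loss of H from C4a re-aromatises ring A and the enol tautomerises, so C4 has moved from C8a to C4a and the five-membered ring has become six-membered ring C (one-atom ring expansion, not a new closure) while the seven-membered carbocycle contracts back to benzene. The closest known reaction types are the rhodium-catalysed Buchner cyclisation of 1-diazo-4-arylbutan-2-ones to dihydroazulenones with their acid-induced rearrangement to 2-tetralones, and the conversion of aryloxy diazoketones into chroman-3-ones. No lasting stereocentre is made: C2 stays racemic, the sp3 centres at C4, C4a and C8a of 8/9 vanish again, and configuration is set in step 5. The selectivity needed is attack on ring A rather than on ring B (which would close a 2-indanone), and it rests on three ortho/para oxygen donors at C4a against two at the ortho carbon of ring B; the two ortho positions of ring A are equivalent, so no regiochemical question arises there.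

**Step 5**
Reactants: 10 (±)-5,7-bis(benzyloxy)-2-[3,4,5-tris(benzyloxy)phenyl]chroman-3-one
Product: 11 (2R,3R)-5,7-bis(benzyloxy)-2-[3,4,5-tris(benzyloxy)phenyl]chroman-3-ol (penta-O-benzyl-(−)-epigallocatechin)
Conditions: RuCl2[(S)-xylBINAP][(S)-DAIPEN] (0.5 mol %), KOt-Bu (cat.), H2 (50 bar), i-PrOH–toluene, rt
Reagents that add atoms: none
Why: Noyori asymmetric hydrogenation under dynamic kinetic resolution, as known for 2-aryl- and 2-alkoxycyclohexanones: KOt-Bu should racemise C2 through the enolate faster than the chiral ruthenium hydride reduces the matched (2R)-ketone, and hydride delivery to C3 from the face opposite the C2 aryl group sets the 2,3-cis (2R,3R) pair in one step, the homogeneous catalyst leaving the benzyl ethers intact.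

**Step 6**
Reactants: 11 penta-O-benzyl-(−)-epigallocatechin; 12 3,4,5-tris(benzyloxy)benzoic acid
Product: 13 (2R,3R)-5,7-bis(benzyloxy)-2-[3,4,5-tris(benzyloxy)phenyl]chroman-3-yl 3,4,5-tris(benzyloxy)benzoate (octa-O-benzyl-(−)-epigallocatechin gallate)
Conditions: DCC, DMAP, CH2Cl2, rt
Reagents that add atoms: none
Why: Steglich esterification of the only free hydroxyl group proceeds at oxygen, so C3 keeps its configuration.

**Step 7**
Reactants: 14 (−)-epicatechin
Product: 15 (2R,3R)-5,7-bis(benzyloxy)-2-[3,4-bis(benzyloxy)phenyl]chroman-3-ol (tetra-O-benzyl-(−)-epicatechin)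
Conditions: BnBr, K2CO3, DMF, 0 °C to rt
Reagents that add atoms: benzyl bromide, BrCc1ccccc1
Why: Williamson etherification with a carbonate base alkylates only the four phenols and not the secondary alcohol, and the low temperature keeps C2 from epimerising.

**Step 8**
Reactants: 15 tetra-O-benzyl-(−)-epicatechin
Product: 16 (2R,3R,4S)-5,7-bis(benzyloxy)-2-[3,4-bis(benzyloxy)phenyl]-4-(2-ethoxyethoxy)chroman-3-ol (4β-ether)
Conditions: DDQ, 2-ethoxyethanol, CH2Cl2, rt
Reagents that add atoms: 2-ethoxyethanol, CCOCCO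
Why: Oxidative benzylic C–H etherification, known for benzylated flavan-3-ols: DDQ removes hydride from C4, which is activated by the three oxygens of ring A, and the alcohol adds from the β face, trans to the 3-OH, giving the 4β ether as a storable leaving group.

**Step 9**
Reactants: 16 4β-(2-ethoxyethoxy) alcohol; 12 3,4,5-tris(benzyloxy)benzoic acid
Product: 17 (2R,3R,4S)-5,7-bis(benzyloxy)-2-[3,4-bis(benzyloxy)phenyl]-4-(2-ethoxyethoxy)chroman-3-yl 3,4,5-tris(benzyloxy)benzoate
Conditions: DCC, DMAP, CH2Cl2, rt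
Reagents that add atoms: none
Why: Steglich esterification under neutral conditions acylates the 3-OH without ionising the acid-labile C4 ether, and no stereocentre is touched.

**Step 10**
Reactants: 17 galloylated 4β-ether (electrophile); 13 octa-O-benzyl-(−)-epigallocatechin gallate (nucleophile, in excess, the surplus recovered)
Product: 18 pentadeca-O-benzyl derivative of the target, (2R,3R,4R) in the upper and (2R,3R) in the lower unit, C4(upper)–C8(lower) bond
Conditions: TMSOTf (cat.), CH2Cl2, −78 °C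
Reagents that add atoms: none
Why: Biomimetic Friedel–Crafts alkylation known for benzylated, galloylated flavan-3-ols: the Lewis acid ionises the C4 ether, the α-oriented 3-O-galloyl group shields the α face so that C8 of 13 (more accessible and more nucleophilic than C6) attacks from the β face and sets the 3,4-trans (4R) centre.

**Step 11**
Reactants: 18 pentadeca-O-benzyl dimer
Product: 19 (−)-epicatechin 3-O-gallate-(4β→8)-(−)-epigallocatechin 3-O-gallate (target)
Conditions: H2 (1 atm), Pd(OH)2/C, THF–MeOH–H2O, rt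
Reagents that add atoms: none
Why: Catalytic hydrogenolysis cleaves all fifteen benzyl aryl ethers under neutral conditions that should spare the two gallate esters, the interflavan bond and the five stereocentres.

**Compound list**
1 | 3,4,5-tris(benzyloxy)benzaldehyde | O=Cc1cc(OCc2ccccc2)c(OCc2ccccc2)c(OCc2ccccc2)c1 | starting material
2 | (±)-2,2,2-trichloro-1-[3,4,5-tris(benzyloxy)phenyl]ethanol | OC(c1cc(OCc2ccccc2)c(OCc2ccccc2)c(OCc2ccccc2)c1)C(Cl)(Cl)Cl | intermediate
3 | 3,5-bis(benzyloxy)phenol | Oc1cc(OCc2ccccc2)cc(OCc2ccccc2)c1 | starting material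
4 | (±)-2,2-dichloro-3-[3,4,5-tris(benzyloxy)phenyl]oxirane (not isolated) | ClC1(Cl)OC1c1cc(OCc2ccccc2)c(OCc2ccccc2)c(OCc2ccccc2)c1 | intermediate
5 | (±)-2-[3,5-bis(benzyloxy)phenoxy]-2-[3,4,5-tris(benzyloxy)phenyl]acetic acid | OC(=O)C(Oc1cc(OCc2ccccc2)cc(OCc2ccccc2)c1)c1cc(OCc2ccccc2)c(OCc2ccccc2)c(OCc2ccccc2)c1 | intermediate
6 | mixed anhydride of 5 with isobutyl hydrogen carbonate (not isolated) | CC(C)COC(=O)OC(=O)C(Oc1cc(OCc2ccccc2)cc(OCc2ccccc2)c1)c1cc(OCc2ccccc2)c(OCc2ccccc2)c(OCc2ccccc2)c1 | intermediate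
7 | (±)-1-diazo-3-[3,5-bis(benzyloxy)phenoxy]-3-[3,4,5-tris(benzyloxy)phenyl]propan-2-one | [N-]=[N+]=CC(=O)C(Oc1cc(OCc2ccccc2)cc(OCc2ccccc2)c1)c1cc(OCc2ccccc2)c(OCc2ccccc2)c(OCc2ccccc2)c1 | intermediate
8 | norcaradiene adduct: 2-aryl-furan-3-one ring (O1, C2, C3, C4, C8a) whose C4 also bonds to C4a, forming the cyclopropane C4–C4a–C8a fused to a 5,7-bis(benzyloxy)cyclohexa-1,3-diene; diastereomer mixture, racemic (not isolated) | O=C1C(c2cc(OCc3ccccc3)c(OCc3ccccc3)c(OCc3ccccc3)c2)OC23C=C(OCc4ccccc4)C=C(OCc4ccccc4)C2C13 | intermediate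
9 | (±)-5,7-bis(benzyloxy)-2-[3,4,5-tris(benzyloxy)phenyl]-2H-cyclohepta[b]furan-3(3aH)-one, valence tautomer of 8 (not isolated) | O=C1C(c2cc(OCc3ccccc3)c(OCc3ccccc3)c(OCc3ccccc3)c2)OC2=CC(OCc3ccccc3)=CC(OCc3ccccc3)=CC12 | intermediate
10 | (±)-5,7-bis(benzyloxy)-2-[3,4,5-tris(benzyloxy)phenyl]chroman-3-one | O=C1Cc2c(OCc3ccccc3)cc(OCc3ccccc3)cc2OC1c1cc(OCc2ccccc2)c(OCc2ccccc2)c(OCc2ccccc2)c1 | intermediate
11 | (2R,3R)-5,7-bis(benzyloxy)-2-[3,4,5-tris(benzyloxy)phenyl]chroman-3-ol | O[C@@H]1Cc2c(OCc3ccccc3)cc(OCc3ccccc3)cc2O[C@@H]1c1cc(OCc2ccccc2)c(OCc2ccccc2)c(OCc2ccccc2)c1 | intermediate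
12 | 3,4,5-tris(benzyloxy)benzoic acid | OC(=O)c1cc(OCc2ccccc2)c(OCc2ccccc2)c(OCc2ccccc2)c1 | starting material
13 | octa-O-benzyl-(−)-epigallocatechin gallate, (2R,3R) | O=C(O[C@@H]1Cc2c(OCc3ccccc3)cc(OCc3ccccc3)cc2O[C@@H]1c1cc(OCc2ccccc2)c(OCc2ccccc2)c(OCc2ccccc2)c1)c1cc(OCc2ccccc2)c(OCc2ccccc2)c(OCc2ccccc2)c1 | intermediate
14 | (−)-epicatechin, (2R,3R) | O[C@@H]1Cc2c(O)cc(O)cc2O[C@@H]1c1ccc(O)c(O)c1 | starting material
15 | 5,7,3',4'-tetra-O-benzyl-(−)-epicatechin, (2R,3R) | O[C@@H]1Cc2c(OCc3ccccc3)cc(OCc3ccccc3)cc2O[C@@H]1c1ccc(OCc2ccccc2)c(OCc2ccccc2)c1 | intermediate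
16 | (2R,3R,4S)-5,7-bis(benzyloxy)-2-[3,4-bis(benzyloxy)phenyl]-4-(2-ethoxyethoxy)chroman-3-ol | O[C@@H]1[C@@H](OCCOCC)c2c(OCc3ccccc3)cc(OCc3ccccc3)cc2O[C@@H]1c1ccc(OCc2ccccc2)c(OCc2ccccc2)c1 | intermediate
17 | 3-O-[3,4,5-tris(benzyloxy)benzoyl] derivative of 16, (2R,3R,4S) | O=C(O[C@@H]1[C@@H](OCCOCC)c2c(OCc3ccccc3)cc(OCc3ccccc3)cc2O[C@@H]1c1ccc(OCc2ccccc2)c(OCc2ccccc2)c1)c1cc(OCc2ccccc2)c(OCc2ccccc2)c(OCc2ccccc2)c1 | intermediate
18 | pentadeca-O-benzyl epicatechin gallate-(4β→8)-epigallocatechin gallate | O=C(O[C@@H]1[C@@H](c2c(OCc4ccccc4)cc(OCc4ccccc4)c3c2O[C@H](c2cc(OCc4ccccc4)c(OCc4ccccc4)c(OCc4ccccc4)c2)[C@H](OC(=O)c2cc(OCc4ccccc4)c(OCc4ccccc4)c(OCc4ccccc4)c2)C3)c2c(OCc4ccccc4)cc(OCc4ccccc4)cc2O[C@@H]1c1ccc(OCc4ccccc4)c(OCc4ccccc4)c1)c1cc(OCc4ccccc4)c(OCc4ccccc4)c(OCc4ccccc4)c1 | intermediate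
19 | (−)-epicatechin 3-O-gallate-(4β→8)-(−)-epigallocatechin 3-O-gallate (CNP0296769.1) | O=C(O[C@@H]1[C@@H](c2c(O)cc(O)c3c2O[C@H](c2cc(O)c(O)c(O)c2)[C@H](OC(=O)c2cc(O)c(O)c(O)c2)C3)c2c(O)cc(O)cc2O[C@@H]1c1ccc(O)c(O)c1)c1cc(O)c(O)c(O)c1 | target

**Total step count:** 11.
**Longest linear sequence:** 8 steps (steps 1–6, 10, 11, from aldehyde 1).

**Steps most likely to fail**

**Step 4.**
- Risk: the carbene may be used up by attack on ring B or by dimerisation before it reaches the C8a=C4a bond. The dearomatised adduct may also decompose before it rearranges.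
- Fallback: it sets out from 5 and comes back at 10, and it keeps a one-atom ring expansion of an isolated five-membered ring. Acid 5 is closed with (CF3CO)2O in CH2Cl2 by intramolecular Friedel–Crafts acylation onto ring A to (±)-4,6-bis(benzyloxy)-2-[3,4,5-tris(benzyloxy)phenyl]benzofuran-3(2H)-one F1. The carbonyl group of F1 is methylenated with Cp2TiMe2 in toluene at 70 °C (Petasis olefination, tolerant of the enolisable C2–H) to (±)-4,6-bis(benzyloxy)-3-methylidene-2-[3,4,5-tris(benzyloxy)phenyl]-2,3-dihydrobenzofuran F2. PhI(OH)OTs in 95 % MeOH at 0 °C then puts trivalent iodine on the exocyclic CH2 and oxygen on C3, after which ring A migrates from C3 to the CH2 carbon as PhI leaves. This oxidative ring expansion is known for 1-methylidene benzocycloalkanes and should give 10.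

**Step 5.**
- Risk: racemisation at C2 may be too slow relative to reduction, or the catalyst may discriminate poorly between the faces, so that enantiomeric purity erodes.
- Fallback: it sets out from 10 and comes back at 11. LiBH(s-Bu)3 in THF at −78 °C reduces racemic 10 from the face opposite the aryl group to the racemic 2,3-cis alcohol F3. Steglich esterification with (S)-2-methoxy-2-phenylacetic acid gives the (2R,3R) ester F4 and the (2S,3S) ester F5, which are separated by chromatography or crystallisation. K2CO3 in MeOH–THF then cleaves F4 to 11.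

**Step 10.**
- Risk: the cation from 17 may be captured by C8 or C6 of a second molecule of 17 or of product 18, which leads to oligomerisation and consumes the precious nucleophile.
- Fallback: it sets out from 17 and comes back at 19. NBS in CH2Cl2 at −78 °C brominates C8 of ring A of 17 to the 8-bromo electrophile F6, which can no longer act as a C8 nucleophile. Coupling of F6 with an equimolar amount of 13 under Lewis-acid activation gives the 8-bromo dimer F7. Hydrogenolysis over Pd(OH)2/C with Et3N removes the bromine together with the fifteen benzyl groups and gives 19.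

**Further compounds**
F1 | step 4 | (±)-4,6-bis(benzyloxy)-2-[3,4,5-tris(benzyloxy)phenyl]benzofuran-3(2H)-one | O=C1c2c(OCc3ccccc3)cc(OCc3ccccc3)cc2OC1c1cc(OCc2ccccc2)c(OCc2ccccc2)c(OCc2ccccc2)c1
F2 | step 4 | (±)-4,6-bis(benzyloxy)-3-methylidene-2-[3,4,5-tris(benzyloxy)phenyl]-2,3-dihydrobenzofuran | C=C1c2c(OCc3ccccc3)cc(OCc3ccccc3)cc2OC1c1cc(OCc2ccccc2)c(OCc2ccccc2)c(OCc2ccccc2)c1
F3 | step 5 | racemic 2,3-cis-5,7-bis(benzyloxy)-2-[3,4,5-tris(benzyloxy)phenyl]chroman-3-ol (both enantiomers) | O[C@@H]1Cc2c(OCc3ccccc3)cc(OCc3ccccc3)cc2O[C@@H]1c1cc(OCc2ccccc2)c(OCc2ccccc2)c(OCc2ccccc2)c1.O[C@H]1Cc2c(OCc3ccccc3)cc(OCc3ccccc3)cc2O[C@H]1c1cc(OCc2ccccc2)c(OCc2ccccc2)c(OCc2ccccc2)c1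
F4 | step 5 | (2R,3R)-5,7-bis(benzyloxy)-2-[3,4,5-tris(benzyloxy)phenyl]chroman-3-yl (S)-2-methoxy-2-phenylacetate | O=C(O[C@@H]1Cc2c(OCc3ccccc3)cc(OCc3ccccc3)cc2O[C@@H]1c1cc(OCc2ccccc2)c(OCc2ccccc2)c(OCc2ccccc2)c1)[C@@H](OC)c1ccccc1
F5 | step 5 | (2S,3S)-5,7-bis(benzyloxy)-2-[3,4,5-tris(benzyloxy)phenyl]chroman-3-yl (S)-2-methoxy-2-phenylacetate | O=C(O[C@H]1Cc2c(OCc3ccccc3)cc(OCc3ccccc3)cc2O[C@H]1c1cc(OCc2ccccc2)c(OCc2ccccc2)c(OCc2ccccc2)c1)[C@@H](OC)c1ccccc1
F6 | step 10 | 8-bromo derivative of 17 | O=C(O[C@@H]1[C@@H](OCCOCC)c2c(OCc3ccccc3)cc(OCc3ccccc3)c(Br)c2O[C@@H]1c1ccc(OCc2ccccc2)c(OCc2ccccc2)c1)c1cc(OCc2ccccc2)c(OCc2ccccc2)c(OCc2ccccc2)c1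
F7 | step 10 | derivative of 18 with bromine at C8 of the upper unit | O=C(O[C@@H]1[C@@H](c2c(OCc4ccccc4)cc(OCc4ccccc4)c3c2O[C@H](c2cc(OCc4ccccc4)c(OCc4ccccc4)c(OCc4ccccc4)c2)[C@H](OC(=O)c2cc(OCc4ccccc4)c(OCc4ccccc4)c(OCc4ccccc4)c2)C3)c2c(OCc4ccccc4)cc(OCc4ccccc4)c(Br)c2O[C@@H]1c1ccc(OCc4ccccc4)c(OCc4ccccc4)c1)c1cc(OCc4ccccc4)c(OCc4ccccc4)c(OCc4ccccc4)c1
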